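## Structural features

The target is a trinor-eremophilane: two six-membered carbocycles fused through C5–C10, twelve skeletal carbons (C1–C10 plus the methyls C14 on C5 and C15 on C4), esterified at O3 with (2E,4E,6S)-6-methylocta-2,4-dienoic acid. Ring A (C1–C5, C10) carries four contiguous stereocentres: C2 (free hydroxyl), C3 (acyloxy), C4 (secondary methyl) and C5 (quaternary, angular methyl). Read in the usual orientation, both methyls and O3 are β and O2 is α, so O2 and O3 are trans-diaxial on a half-chair locked by the axial C14 methyl; the absolute configuration is 2R,3R,4R,5S. Ring B (C5–C10) is a cross-conjugated 2-hydroxycyclohexa-2,5-dienone, C6=C7(OH)–C8(=O)–C9=C10, the enol (diosphenol) of a 7,8-dione. Fragile points are this diosphenol (cleaved by peracids and alkaline peroxide), the C2 hydroxyl (δ to the C8 carbonyl through C9=C10, so open to vinylogous dehydration), the 4,4-disubstituted dienone (cationic shifts in strong acid), and the α-branched stereocentre of the side chain at its aldehyde stage. The real difficulty is the vicinal C4/C5 pair with a quaternary C5 between two sp2 carbons, and placing the acyl group on the more hindered ring A oxygen (O3 is flanked by C4–CH3 and syn-axial to C14). The key step uses the fact that ring B, one oxidation level lower at C8, is a 1,4-cyclohexadiene with C6=C7 and C9=C10 on either side of C8 and with C5 and C10 shared with ring A. A diene C5=C6–C7=C8 and an alkyne C9≡C10, joined through C4–C3=C2–C1, therefore give both rings at once, and the Z-alkene C2=C3 of the tether is the later handle for the trans-diaxial O2/O3 pattern.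

## Logic of the disconnections

24 ⇒ 23 ⇒ 22. The C7–O bond is removed first: the enol of the 7,8-dione is an isomer of the α,β-epoxy ketone 23, whose oxirane comes from C6=C7 of 22. C7 is the α-carbon of an enone and C6 is the less substituted of the two β-carbons (C6 against C10), so substitution decides the site. The gain is an intermediate without enol. The demand is a non-hydrolytic peroxide so that the ester survives, and an isomerisation mild enough to keep the C2 hydroxyl.

22 ⇒ 17 + 21, and 17 ⇒ 16. The C3–O(acyl) bond is cut, then both ring A C–O bonds. The trans-diaxial hydroxy ester is the diaxial (Fürst–Plattner) opening product of the 2α,3α-oxirane of 17 by the carboxylate of 21 at C3, and a peracid should place that oxirane on the face of C2=C3 remote from the axial C14 of 16. Ring opening puts the acyl group on the more hindered oxygen by stereoelectronics, where acylation of a diol would choose O2, and it needs no protecting group. The oxirane must be α: a β-oxirane would open diaxially at C2 and give the 2-acyloxy-3-hydroxy regioisomer. The demand is axial attack at C3 syn to C14.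

21 ⇒ 20 ⇒ 19 ⇒ 18. The C4=C5 bond of the acid is cut by Horner–Wadsworth–Emmons logic with a four-carbon phosphonate, and the aldehyde 19 comes from the chiral-pool alcohol 18. The gain is a three-step convergent branch. The demand is that the α-branched aldehyde is made and consumed without enolisation.

16 ⇒ 15. The C8 carbonyl is traced to a doubly allylic methyl ether. This keeps C8 at the oxidation level that an enol-ether diene delivers and marks the only C–H that a hydride abstractor should take. The demand is selectivity for the C8–H over the doubly allylic C1–H2.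

15 ⇒ 14. C5–C10 and C8–C9 are cut together (the [4+2] retron). Two rings, two C–C bonds, the quaternary C5 and both ring B alkenes disappear, leaving an acyclic trienyne with one stereocentre (C4). The demand is a metal-templated cycloaddition, because an unactivated alkyne and an electron-rich diene will not combine thermally, with C4 controlling the face at C5.

14 ⇒ 13 ⇒ 12. The alkynyl C–Si bond and the sp2–sp2 bond C6–C7 are cut. Cross-coupling an (E)-alkenyl iodide with an (E)-alkoxyvinyl boron reagent fixes both diene geometries, which a methoxymethylene Wittig reaction on an enal would not. The silyl group keeps the alkyne C–H away from the basic steps. The demand is a coupling mild enough for a skipped enyne.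

12 ⇒ 8 + 11 (11 ⇐ 10 ⇐ 9). C2=C3 is cut by Z-selective Wittig logic, with C1, C2, C9 and C10 coming from the four-carbon ylide. The demand is that the α-stereocentre of 8, which is also allylic, survives the ylide.

8 ⇒ 7 ⇒ 6 ⇒ 5 ⇒ 4. C5–C14 and C6–I are cut: syn carboalumination of the alkyne of 4 and iodinolysis of 5 build the (E)-trisubstituted alkene with full geometric control. The stereocentre is never α to a ketone, which it would be if C5=C6 were made by olefination of a methyl ketone. The demand is tolerance of the silyl ether by AlMe3.

4 ⇒ 3 ⇒ 2 ⇒ 1. The C5≡C6 bond is cut (one-carbon homologation of the ester carbon via 3). C4 comes from the chiral pool. Because the ester carbon of 1 becomes C5 and its CH2O carbon becomes C3, the (S)-ester is required; the same operations on the (R)-ester would give the enantiomer of 14.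

## Other disconnections considered

Alternative 1: The cut is at C5–C14 with a sacrificial C10–C14 bond, so the angular methyl is carried as the methylene of a cyclopropane across C5 and C10. Forward, the homoallylic alcohol A1 (Δ5(10)-octalin with the C3 hydroxyl, the C4 methyl and a ketal at C8) would be treated with Et2Zn/CH2I2. The zinc alkoxide at O3 holds IZnCH2I and passes the methylene to the tetrasubstituted C5=C10 bond on its own face, giving cyclopropane A2.
- In A2 the hydroxyl, methyl and bridge lie on one face, which in the numbering and orientation of the target is the β face (3β,4β,5β,10β); an α label for that SMILES fits only a mirror-image drawing.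
- In its favour: a covalently bound directing group is a more dependable source of face control at a quaternary carbon than the conformational bias of the chosen plan, and the methylene transfer is concerted. On the certainty of C5 relative to O3 and C15 this alternative is the better one.
- Against it: A1 already needs the cis C3/C4 pair on a pre-formed decalin, and the hydroxyl is homoallylic, not allylic. The bridge must later open at C10–C14 and not at C5–C10; both bonds are similarly placed toward the C8 enol after ketal removal, and the wrong cleavage would enlarge ring B. The C2 oxygen, C6=C7 and the C7 hydroxyl would each need a separate oxidation.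
- Comparison: the alternative makes one C–C bond on an existing bicycle, whereas the [4+2] makes both rings and delivers ring B with C6=C7, C9=C10 and an oxidised C8. Its mechanism is the more predictable; its step count should be clearly higher.

Alternative 2: The cuts are C5–C10 and C6–C7. Forward, the enolised β-diketone A3 would be irradiated at 350 nm. The enol C10=C7 adds across the tethered 1,1-disubstituted alkene C5=C6, and retro-aldol cleavage of the cyclobutanol (C10–C7) gives the 1,5-diketone A4, a ring A cyclohexanone with the quaternary C5 and a 3-oxobutyl chain ready for aldol closure of ring B.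
- In its favour: ring A arrives with O2 and O3 already differentiated (silyl against 4-methoxybenzyl), so the ester can be placed without any regiochemical question. This is better than the chosen plan, which relies on a diaxial epoxide opening at a hindered carbon. The later aldol condensation and an α′-oxidation at C7 to the diosphenol are at least as simple as the dienone epoxidation used here.
- Against it: A3 needs three contiguous stereocentres in an open chain and two protecting groups. A four-atom tether between enol and alkene gives no rule-of-five bias, so crossed adducts are possible. The face at C5 depends on the folding of a flexible chain in a stepwise triplet biradical process, which is less templated than a metallacycle. Ring B is not formed in the key step.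
- Comparison: the quaternary centre is made in both plans under substrate control of uncertain size, so they are equal there; the alternative is better on oxygen differentiation and worse on ring count per step, on protecting-group load and on the expected length to A3.

Alternative 3: The cut is C9–C10. Forward, the achiral dienone A5 would condense at its side-chain methyl ketone with a chiral primary amine; the enamine attacks through C9 one of the two enantiotopic β-carbons (C10) and closes ring B, giving the cis-fused enedione A6 with C5 set by the catalyst.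
- In its favour: absolute configuration at the quaternary carbon comes from a catalyst acting on achiral material, this desymmetrisation type is well established for 4,4-disubstituted cyclohexadienones, and the bicycle is reached in very few steps. On absolute stereocontrol and on brevity up to the bicycle it is better than the chosen plan.
- Against it: in A6 the remaining enone is C3=C4–C2=O in ring A and C8 is a saturated ketone, so the oxidation pattern is on the wrong ring. C15 is missing and would have to be added at C4 cis to the angular methyl on a cis-fused decalin, the sense least likely from steric control. O3, reduction at C2, two dehydrogenations in ring B and the C7 hydroxyl would follow, and the new C10 stereocentre is later destroyed.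
- Comparison: the enamine Michael addition is mechanistically simpler and better understood than the rhodium cycle, but after the key step this route should be markedly longer and less certain than one in which C4, C5 and the ring B unsaturation arrive together.

Key step: step 9

Remarks on the chemistry:
- Assumption: (E)-2-(2-methoxyethenyl)-4,4,5,5-tetramethyl-1,3,2-dioxaborolane is taken as a purchasable reagent; the ethyl analogue would serve equally, because the alkyl group leaves as the alcohol in step 10.
- Descriptor: by the sequence rule the stereocentre of 14 is 5S (the C(CH3)= branch outranks the CH= branch); a 5R label on this SMILES would name the enantiomer.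
- Precursor design: the constitution of 14 is unchanged. Its assembly is changed so that the alkyne C–H is masked as a silyl derivative until the last step, the enol ether geometry is fixed by cross-coupling, and the stereocentre is never α to a ketone.

## Route

Step 1
Reactants: 1 methyl (S)-3-hydroxy-2-methylpropanoate
Product: 2 methyl (S)-3-[(tert-butyldimethylsilyl)oxy]-2-methylpropanoate
Conditions: TBSCl, imidazole, CH2Cl2, 0 °C → 23 °C
Reagents that add atoms: tert-butyldimethylsilyl chloride, CC(C)(C)[Si](C)(C)Cl
Why: Standard silylation of a primary alcohol; the stereocentre is not touched and the ether withstands iBu2AlH, AlMe3 and iodine.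

Step 2
Reactants: 2 methyl (S)-3-[(tert-butyldimethylsilyl)oxy]-2-methylpropanoate
Product: 4 (R)-tert-butyldimethyl[(2-methylbut-3-yn-1-yl)oxy]silane, via silyloxy aldehyde 3 (not isolated)
Conditions: iBu2AlH, CH2Cl2, −78 °C; then MeOH, K2CO3, dimethyl (1-diazo-2-oxopropyl)phosphonate, −78 °C → 23 °C
Reagents that add atoms: dimethyl (1-diazo-2-oxopropyl)phosphonate, CC(=O)C(=[N+]=[N-])P(=O)(OC)OC
Why: Half-reduction of the ester gives an aluminium hemiacetal that releases aldehyde 3 in methanol, and the Ohira–Bestmann (Seyferth–Gilbert) homologation converts it in the same flask to the alkyne, so the epimerisable aldehyde is never handled. The descriptor changes from S to R only because the priorities change.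

Step 3
Reactants: 4 (R)-tert-butyldimethyl[(2-methylbut-3-yn-1-yl)oxy]silane
Product: 6 tert-butyl{[(2R,3E)-4-iodo-2,3-dimethylbut-3-en-1-yl]oxy}dimethylsilane, via alkenylalane 5 (not isolated)
Conditions: AlMe3, Cp2ZrCl2 (0.3 equiv), CH2Cl2, 0 → 23 °C; then I2, THF, −30 → 0 °C
Reagents that add atoms: trimethylaluminium, C[Al](C)C; iodine, [I][I]
Why: Negishi zirconium-catalysed carboalumination adds CH3 (the future C14) and aluminium syn across the terminal alkyne with the methyl at the internal carbon, and iodinolysis of the C–Al bond with retention gives the (E)-iodide only. No base strong enough to touch the propargylic stereocentre is present.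

Step 4
Reactants: 6 tert-butyl{[(2R,3E)-4-iodo-2,3-dimethylbut-3-en-1-yl]oxy}dimethylsilane
Product: 7 (2R,3E)-4-iodo-2,3-dimethylbut-3-en-1-ol
Conditions: camphorsulfonic acid (cat.), MeOH/CH2Cl2, 0 → 23 °C
Reagents that add atoms: none
Why: Acid-catalysed methanolysis of a primary silyl ether; the alkenyl iodide and the allylic stereocentre are inert to these conditions.

Step 5
Reactants: 7 (2R,3E)-4-iodo-2,3-dimethylbut-3-en-1-ol
Product: 8 (2R,3E)-4-iodo-2,3-dimethylbut-3-enal
Conditions: Dess–Martin periodinane, CH2Cl2, 0 → 23 °C; filtered through a short silica pad and used at once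
Reagents that add atoms: none
Why: Dess–Martin oxidation is non-basic, so the α-stereocentre (both α to the formyl group and allylic) should be preserved; the crude aldehyde is taken directly into step 7.

Step 6
Reactants: 9 (4-bromobut-1-yn-1-yl)trimethylsilane
Product: 10 triphenyl[4-(trimethylsilyl)but-3-yn-1-yl]phosphonium bromide
Conditions: PPh3, MeCN, 80 °C
Reagents that add atoms: triphenylphosphine, c1ccc(cc1)P(c1ccccc1)c1ccccc1
Why: SN2 quaternisation of a primary bromide; the silyl cap removes the alkyne C–H that would otherwise compete with ylide formation in step 7.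

Step 7
Reactants: 10 triphenyl[4-(trimethylsilyl)but-3-yn-1-yl]phosphonium bromide; 8 (2R,3E)-4-iodo-2,3-dimethylbut-3-enal
Product: 12 trimethyl[(4Z,6S,7E)-8-iodo-6,7-dimethylocta-4,7-dien-1-yn-1-yl]silane, via phosphonium ylide 11 (not isolated)
Conditions: 10, NaN(SiMe3)2, THF, −78 → 0 °C; then 8, THF, −78 → −20 °C
Reagents that add atoms: none
Why: A non-stabilised ylide under lithium-free conditions gives the Z-alkene through the kinetically favoured cis-oxaphosphetane (Wittig reaction), building C2=C3 with C1, C10 and C9 attached. Addition at −78 °C is expected to be faster than enolisation of 8, and the alkenyl iodide is inert to the ylide.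

Step 8
Reactants: 12 trimethyl[(4Z,6S,7E)-8-iodo-6,7-dimethylocta-4,7-dien-1-yn-1-yl]silane
Product: 14 (1E,3E,5S,6Z)-1-methoxy-4,5-dimethyldeca-1,3,6-trien-9-yne, via silylated trienyne 13 (not isolated)
Conditions: (E)-MeOCH=CH–B(pin) (1.3 equiv), PdCl2(dppf) (5 mol%), K3PO4, THF/H2O, 45 °C; then MeOH, K2CO3 (cat.), 23 °C; chromatography on Et3N-treated silica
Reagents that add atoms: (E)-2-(2-methoxyethenyl)-4,4,5,5-tetramethyl-1,3,2-dioxaborolane, CO/C=C/B1OC(C)(C)C(C)(C)O1
Why: Suzuki–Miyaura coupling of an alkenyl iodide with an alkenylboronate keeps the geometry of both partners, so the (1E,3E)-dienol ether is formed as a single isomer. Once the iodide is consumed, basic methanolysis removes the alkynyl silyl group without touching the enol ether or the skipped enyne.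

Step 9
Reactants: 14 (1E,3E,5S,6Z)-1-methoxy-4,5-dimethyldeca-1,3,6-trien-9-yne
Product: 15 (2R,4aR,5S)-2-methoxy-4a,5-dimethyl-2,4a,5,8-tetrahydronaphthalene
Conditions: [RhCl(cod)]2 (5 mol%), AgSbF6 (10 mol%), ClCH2CH2Cl, 25 → 50 °C, 0.02 M; catalyst solution filtered from AgCl before 14 is added
Reagents that add atoms: none
Why: Chloride abstraction gives the [Rh(cod)]+ fragment of monovalent rhodium, which binds the s-cis diene C5=C6–C7=C8 and the tethered alkyne; oxidative cyclisation forms C5–C10 and a rhodacycle of trivalent rhodium (vinyl at C9, allyl over C6–C8), and reductive elimination forms C8–C9 and frees the catalyst. This is the known rhodium-catalysed intramolecular [4+2] cycloaddition of dienynes, used here at the demanding end of its range (four-atom tether, diene terminus that becomes quaternary), which is why the rigid Z-alkene is kept in the tether to hold the alkyne over the diene. Ring B closes as the formal [4+2] adduct from the four diene carbons and the two alkyne carbons; ring A closes in the same event through C4–C3=C2–C1 as a six-membered ring in which C10 becomes the fusion carbon and C9 stays outside ring A. C5 is set by the resident C4 centre: in the half-chair-like array of the forming ring A the C4 methyl should occupy the pseudo-equatorial site anti to the incoming alkyne and metal while the small C4–H eclipses C5=C6, which puts C14 and C15 cis. C8 follows from suprafacial addition to the (E,E)-diene, which places OMe cis to C4 across ring B (2R), and this centre is erased in step 10. The step needs chemoselectivity for the diene over the isolated C2=C3 alkene (only the diene can chelate together with the alkyne), regiochemistry (fixed by the tether) and π-facial selectivity (from C4). The E geometry at C5=C6 keeps the tether on the outside of the diene and the E enol ether keeps OMe outside, so the s-cis form stays accessible. Removing AgCl first keeps free silver ion and adventitious HSbF6 away from the acid-labile dienol ether.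

Step 10
Reactants: 15 (2R,4aR,5S)-2-methoxy-4a,5-dimethyl-2,4a,5,8-tetrahydronaphthalene
Product: 16 (4aR,5S)-4a,5-dimethyl-5,8-dihydronaphthalen-2(4aH)-one
Conditions: DDQ (1.2 equiv), CH2Cl2/pH 7 buffer, 0 → 23 °C
Reagents that add atoms: water, O
Why: DDQ abstracts hydride from the doubly allylic, oxygen-bearing C8–H (the same reaction type as oxidative cleavage of allylic and benzylic ethers); water adds to the oxocarbenium ion and methanol is lost, giving the cross-conjugated dienone. The quaternary C5 blocks aromatisation, and the C1–H2 position lacks the oxygen lone pair and should react much more slowly.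

Step 11
Reactants: 16 (4aR,5S)-4a,5-dimethyl-5,8-dihydronaphthalen-2(4aH)-one
Product: 17 (4aR,5R,6S,7R)-6,7-epoxy-4a,5-dimethyl-5,6,7,8-tetrahydronaphthalen-2(4aH)-one (2α,3α-oxirane in target numbering)
Conditions: mCPBA, CH2Cl2, 0 °C
Reagents that add atoms: 3-chloroperbenzoic acid, OOC(=O)c1cccc(Cl)c1
Why: Prilezhaev epoxidation picks the only electron-rich alkene (C2=C3), since both dienone double bonds are deactivated. The axial C14 methyl on the homoallylic C5 shields the β face, as the angular methyl does in 2-ene steroids, so the oxirane should form on the α face and set C2 and C3 relative to C5.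

Step 12
Reactants: 18 (S)-2-methylbutan-1-ol
Product: 19 (S)-2-methylbutanal
Conditions: TEMPO (cat.), KBr (cat.), NaOCl (aq., pH 9.5), CH2Cl2, 0 °C; dried CH2Cl2 solution used directly
Reagents that add atoms: none
Why: Oxoammonium (Anelli) oxidation is fast at 0 °C in a buffered two-phase system and is an established way to this aldehyde without loss of configuration; the volatile product is not concentrated.

Step 13
Reactants: 19 (S)-2-methylbutanal
Product: 20 ethyl (2E,4E,6S)-6-methylocta-2,4-dienoate
Conditions: triethyl 4-phosphonocrotonate, LiN(SiMe3)2, THF, −78 °C; then 19, −78 → 0 °C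
Reagents that add atoms: triethyl 4-phosphonocrotonate, CCOC(=O)/C=C/CP(=O)(OCC)OCC
Why: The vinylogous Horner–Wadsworth–Emmons reaction builds the new C4=C5 bond E under thermodynamic control while the reagent carries the E C2=C3 bond. The weakly basic phosphonate anion at low temperature should leave the α-stereocentre of 19 intact.

Step 14
Reactants: 20 ethyl (2E,4E,6S)-6-methylocta-2,4-dienoate
Product: 21 (2E,4E,6S)-6-methylocta-2,4-dienoic acid
Conditions: LiOH·H2O, THF/MeOH/H2O, 23 °C; then 1 M HCl
Reagents that add atoms: lithium hydroxide, [Li+].[OH-]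
Why: Plain saponification; the stereocentre is γ,δ-remote from the carboxylate and not acidic.

Step 15
Reactants: 17 (4aR,5R,6S,7R)-6,7-epoxy-4a,5-dimethyl-5,6,7,8-tetrahydronaphthalen-2(4aH)-one; 21 (2E,4E,6S)-6-methylocta-2,4-dienoic acid
Product: 22 (1R,2R,3R,8aR)-3-hydroxy-1,8a-dimethyl-6-oxo-1,2,3,4,6,8a-hexahydronaphthalen-2-yl (2E,4E,6S)-6-methylocta-2,4-dienoate
Conditions: 21 (1.5 equiv), Co(salen) (C36H52CoN2O2, 10 mol%; salen = N,N′-bis(3,5-di-tert-butylsalicylidene)cyclohexane-1,2-diaminate), air, iPr2NEt, t-BuOMe, 25–40 °C
Reagents that add atoms: none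
Why: The divalent cobalt complex is oxidised by air in the presence of 21 to the trivalent cobalt carboxylate, which activates the oxirane and delivers the carboxylate (catalytic addition of carboxylic acids to cyclohexene-oxide-type epoxides). On the locked half-chair only attack at C3 from the β face gives the diaxial product (Fürst–Plattner rule), which inverts C3 and leaves O2 α, i.e. the target's 3β-acyloxy-2α-hydroxy pattern. Both antipodes of the ligand are available, so the one that cooperates with this inherent bias can be chosen; the near-neutral medium avoids γ-deprotonation at C1 and acid-induced shifts of the dienone.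

Step 16
Reactants: 22 (1R,2R,3R,8aR)-3-hydroxy-1,8a-dimethyl-6-oxo-1,2,3,4,6,8a-hexahydronaphthalen-2-yl (2E,4E,6S)-6-methylocta-2,4-dienoate
Product: 23 (1R,2R,3R,7R,8R,8aR)-7,8-epoxy-3-hydroxy-1,8a-dimethyl-6-oxo-1,2,3,4,6,7,8,8a-octahydronaphthalen-2-yl (2E,4E,6S)-6-methylocta-2,4-dienoate (6α,7α-oxirane in target numbering)
Conditions: t-BuOOH (in decane), DBU, CH2Cl2, 0 → 23 °C
Reagents that add atoms: tert-butyl hydroperoxide, CC(C)(C)OO
Why: Weitz–Scheffer nucleophilic epoxidation: the peroxide anion adds to the less substituted β-carbon C6 (C10 is fully substituted), as in the 1,2-epoxidation of steroidal 1,4-dien-3-ones, from the face anti to C14. The bulky anhydrous peroxide should not cleave the hindered dienoate, and either oxirane face would converge in step 17.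

Step 17
Reactants: 23 (1R,2R,3R,7R,8R,8aR)-7,8-epoxy-3-hydroxy-1,8a-dimethyl-6-oxo-1,2,3,4,6,7,8,8a-octahydronaphthalen-2-yl (2E,4E,6S)-6-methylocta-2,4-dienoate
Product: 24 Septeremophilane G, (1R,2R,3R,8aS)-3,7-dihydroxy-1,8a-dimethyl-6-oxo-1,2,3,4,6,8a-hexahydronaphthalen-2-yl (2E,4E,6S)-6-methylocta-2,4-dienoate
Conditions: H2SO4 (cat.), AcOH/H2O (9:1), 15 °C, short contact time; NaHCO3 quench
Reagents that add atoms: none
Why: Acid-mediated isomerisation of an α,β-epoxy ketone to the diosphenol: the C6–O bond opens (solvent-assisted or by 1,2-hydride shift), C7 keeps its oxygen, and the resulting 7,8-dione rests as the C6=C7 enol conjugated with C8=O. It is the reaction used to make 2-hydroxy-1,4-dien-3-ones and 4-hydroxy-4-en-3-ones in the steroid series; no stereocentre is formed or touched.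

## Compound list

1 | methyl (S)-3-hydroxy-2-methylpropanoate | COC(=O)[C@@H](C)CO | starting material
2 | methyl (S)-3-[(tert-butyldimethylsilyl)oxy]-2-methylpropanoate | COC(=O)[C@@H](C)CO[Si](C)(C)C(C)(C)C | intermediate
3 | (S)-3-[(tert-butyldimethylsilyl)oxy]-2-methylpropanal | O=C[C@@H](C)CO[Si](C)(C)C(C)(C)C | intermediate (not isolated)
4 | (R)-tert-butyldimethyl[(2-methylbut-3-yn-1-yl)oxy]silane | C#C[C@@H](C)CO[Si](C)(C)C(C)(C)C | intermediate
5 | {(1E,3R)-4-[(tert-butyldimethylsilyl)oxy]-2,3-dimethylbut-1-en-1-yl}dimethylalumane | C[Al](C)/C=C(C)/[C@@H](C)CO[Si](C)(C)C(C)(C)C | intermediate (not isolated)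
6 | tert-butyl{[(2R,3E)-4-iodo-2,3-dimethylbut-3-en-1-yl]oxy}dimethylsilane | I/C=C(C)/[C@@H](C)CO[Si](C)(C)C(C)(C)C | intermediate
7 | (2R,3E)-4-iodo-2,3-dimethylbut-3-en-1-ol | I/C=C(C)/[C@@H](C)CO | intermediate
8 | (2R,3E)-4-iodo-2,3-dimethylbut-3-enal | I/C=C(C)/[C@@H](C)C=O | intermediate
9 | (4-bromobut-1-yn-1-yl)trimethylsilane | C[Si](C)(C)C#CCCBr | starting material
10 | triphenyl[4-(trimethylsilyl)but-3-yn-1-yl]phosphonium bromide | C[Si](C)(C)C#CCC[P+](c1ccccc1)(c1ccccc1)c1ccccc1.[Br-] | intermediate
11 | triphenyl[4-(trimethylsilyl)but-3-yn-1-ylidene]-λ5-phosphane | C[Si](C)(C)C#CCC=P(c1ccccc1)(c1ccccc1)c1ccccc1 | intermediate (not isolated)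
12 | trimethyl[(4Z,6S,7E)-8-iodo-6,7-dimethylocta-4,7-dien-1-yn-1-yl]silane | C[Si](C)(C)C#CC/C=C\[C@H](C)/C(C)=C/I | intermediate
13 | trimethyl[(4Z,6S,7E,9E)-10-methoxy-6,7-dimethyldeca-4,7,9-trien-1-yn-1-yl]silane | C[Si](C)(C)C#CC/C=C\[C@H](C)/C(C)=C/C=C/OC | intermediate (not isolated)
14 | (1E,3E,5S,6Z)-1-methoxy-4,5-dimethyldeca-1,3,6-trien-9-yne | C#CC/C=C\[C@H](C)/C(C)=C/C=C/OC | intermediate
15 | (2R,4aR,5S)-2-methoxy-4a,5-dimethyl-2,4a,5,8-tetrahydronaphthalene (4a,5-cis; OMe trans to the 4a-methyl) | C1=CCC2=C[C@H](OC)C=C[C@]2(C)[C@H]1C | intermediate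
16 | (4aR,5S)-4a,5-dimethyl-5,8-dihydronaphthalen-2(4aH)-one | C1=CCC2=CC(=O)C=C[C@]2(C)[C@H]1C | intermediate
17 | (4aR,5R,6S,7R)-6,7-epoxy-4a,5-dimethyl-5,6,7,8-tetrahydronaphthalen-2(4aH)-one | C[C@H]1[C@@H]2O[C@@H]2CC3=CC(=O)C=C[C@]13C | intermediate
18 | (S)-2-methylbutan-1-ol | CC[C@H](C)CO | starting material
19 | (S)-2-methylbutanal | CC[C@H](C)C=O | intermediate
20 | ethyl (2E,4E,6S)-6-methylocta-2,4-dienoate | CC[C@H](C)/C=C/C=C/C(=O)OCC | intermediate
21 | (2E,4E,6S)-6-methylocta-2,4-dienoic acid | CC[C@H](C)/C=C/C=C/C(=O)O | intermediate
22 | (1R,2R,3R,8aR)-3-hydroxy-1,8a-dimethyl-6-oxo-1,2,3,4,6,8a-hexahydronaphthalen-2-yl (2E,4E,6S)-6-methylocta-2,4-dienoate | CC[C@H](C)/C=C/C=C/C(=O)O[C@H]1[C@H](O)CC2=CC(=O)C=C[C@]2(C)[C@H]1C | intermediate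
23 | (1R,2R,3R,7R,8R,8aR)-7,8-epoxy-3-hydroxy-1,8a-dimethyl-6-oxo-1,2,3,4,6,7,8,8a-octahydronaphthalen-2-yl (2E,4E,6S)-6-methylocta-2,4-dienoate | CC[C@H](C)/C=C/C=C/C(=O)O[C@H]1[C@H](O)CC2=CC(=O)[C@@H]3O[C@@H]3[C@]2(C)[C@H]1C | intermediate
24 | Septeremophilane G, (1R,2R,3R,8aS)-3,7-dihydroxy-1,8a-dimethyl-6-oxo-1,2,3,4,6,8a-hexahydronaphthalen-2-yl (2E,4E,6S)-6-methylocta-2,4-dienoate | CC[C@H](C)/C=C/C=C/C(=O)O[C@H]1[C@H](O)CC2=CC(=O)C(O)=C[C@]2(C)[C@H]1C | target

## Step count and least certain steps

Total: 17 steps. Longest linear sequence: 13 steps (1–5, 7–11, 15–17); step 6 and steps 12–14 are side branches.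

Step 9 (key step). The most likely failure is an oxidative cyclisation that is too slow: the diene terminus C5 carries an inside methyl group and the tether closes a six-membered ring, so alkyne oligomerisation through rhodium acetylide or vinylidene species, or acid-mediated loss of the enol ether, may outrun ring closure. The second concern is erosion of π-facial selectivity, because the preference for the pseudo-equatorial C4 methyl is conformational and may be small. Fallback, setting out from 13 and returning at 16: 13 is isolated after the coupling of step 8 (the methanolysis is omitted) and submitted to the same cationic rhodium catalyst; internal silylalkynes are competent partners in this cycloaddition and cannot form acetylides or vinylidenes, so higher temperature and longer times become possible. This should give [(2R,4aR,5S)-2-methoxy-4a,5-dimethyl-2,4a,5,8-tetrahydronaphthalen-1-yl]trimethylsilane F1. DDQ in wet CH2Cl2 as in step 10 would convert it to (4aR,5S)-4a,5-dimethyl-1-(trimethylsilyl)-5,8-dihydronaphthalen-2(4aH)-one F2, and fluoride-induced protodesilylation of this α-silyl enone (Bu4NF, AcOH, THF, 0 °C) would return 16.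

Step 7. The α-hydrogen of 8 is both α to the formyl group and allylic, so deprotonation by the strongly basic ylide may epimerise C4 or move the double bond into conjugation before the Wittig addition occurs; loss of Z selectivity is a lesser risk. Fallback, setting out from 8 and returning at 12: a Still–Gennari olefination with the much less basic anion of methyl bis(2,2,2-trifluoroethoxy)phosphorylacetate (KN(SiMe3)2, 18-crown-6, THF, −78 °C) should give methyl (2Z,4S,5E)-6-iodo-4,5-dimethylhexa-2,5-dienoate F3. Reduction with iBu2AlH gives (2Z,4S,5E)-6-iodo-4,5-dimethylhexa-2,5-dien-1-ol F4, and CBr4/PPh3 converts it to (1E,3S,4Z)-6-bromo-1-iodo-2,3-dimethylhexa-1,4-diene F5. Copper-catalysed substitution of this allylic bromide with Me3SiC≡CMgBr (CuI cat., THF) installs C10 and C9 and gives 12.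

Step 15. Attack at C3 is syn-axial to the angular methyl and gauche to the C4 methyl, so ring opening may be slow enough for attack at C2 through a twist-boat pathway (regioisomeric ester) or for base-induced opening of the oxirane from the γ-position C1 of the enone to compete. Fallback, setting out from 17 and returning at 22: acid-catalysed hydration (aq. HClO4, THF), in which the small nucleophile should follow the diaxial rule, gives (4aR,5R,6R,7R)-6,7-dihydroxy-4a,5-dimethyl-5,6,7,8-tetrahydronaphthalen-2(4aH)-one F6. Selective silylation of the less hindered O2 (Et3SiCl, imidazole, −20 °C) gives (4aR,5R,6R,7R)-6-hydroxy-4a,5-dimethyl-7-[(triethylsilyl)oxy]-5,6,7,8-tetrahydronaphthalen-2(4aH)-one F7. Yamaguchi esterification of the remaining C3 hydroxyl with 21 (2,4,6-trichlorobenzoyl chloride, Et3N, then DMAP, toluene) gives (1R,2R,3R,8aR)-1,8a-dimethyl-6-oxo-3-[(triethylsilyl)oxy]-1,2,3,4,6,8a-hexahydronaphthalen-2-yl (2E,4E,6S)-6-methylocta-2,4-dienoate F8, and HF·pyridine removes the silyl group to give 22.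

Step 17 (and with it step 16). The acid needed to open a deactivated oxirane next to the neopentyl C6 may also ionise the C2 hydroxyl through the dienol (vinylogous dehydration) or trigger an acyl or methyl shift at C6; in step 16 a slow epoxidation would lengthen the exposure of the ester to base. Fallback, setting out from 16 and returning at 24, with the diosphenol made before any sensitive group is present: nucleophilic epoxidation of 16 (H2O2, NaOH, MeOH, 0 °C) gives (3R,4R,4aR,5S)-3,4-epoxy-4a,5-dimethyl-3,4,5,8-tetrahydronaphthalen-2(4aH)-one F9. Acid isomerisation (H2SO4 cat., AcOH) gives (4aS,5S)-3-hydroxy-4a,5-dimethyl-5,8-dihydronaphthalen-2(4aH)-one F10, and acetylation (Ac2O, pyridine, DMAP) gives (8S,8aS)-8,8a-dimethyl-3-oxo-3,5,8,8a-tetrahydronaphthalen-2-yl acetate F11, whose enol ester is inert to peracid. mCPBA then gives the 6,7-epoxide (2α,3α-oxirane in target numbering) 6,7-epoxy-8,8a-dimethyl-3-oxo-3,5,6,7,8,8a-hexahydronaphthalen-2-yl acetate F12. Opening with 21 as in step 15 gives (1R,2R,3R,8aS)-7-acetoxy-3-hydroxy-1,8a-dimethyl-6-oxo-1,2,3,4,6,8a-hexahydronaphthalen-2-yl (2E,4E,6S)-6-methylocta-2,4-dienoate F13, and brief methanolysis of the enol acetate (K2CO3 cat., MeOH, 0 °C), far faster than that of the hindered dienoate, gives 24.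

## Further compounds

F1 | step 9 | [(2R,4aR,5S)-2-methoxy-4a,5-dimethyl-2,4a,5,8-tetrahydronaphthalen-1-yl]trimethylsilane | C1=CCC2=C([Si](C)(C)C)[C@H](OC)C=C[C@]2(C)[C@H]1C
F2 | step 9 | (4aR,5S)-4a,5-dimethyl-1-(trimethylsilyl)-5,8-dihydronaphthalen-2(4aH)-one | C1=CCC2=C([Si](C)(C)C)C(=O)C=C[C@]2(C)[C@H]1C
F3 | step 7 | methyl (2Z,4S,5E)-6-iodo-4,5-dimethylhexa-2,5-dienoate | COC(=O)/C=C\[C@H](C)/C(C)=C/I
F4 | step 7 | (2Z,4S,5E)-6-iodo-4,5-dimethylhexa-2,5-dien-1-ol | OC/C=C\[C@H](C)/C(C)=C/I
F5 | step 7 | (1E,3S,4Z)-6-bromo-1-iodo-2,3-dimethylhexa-1,4-diene | BrC/C=C\[C@H](C)/C(C)=C/I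
F6 | step 15 | (4aR,5R,6R,7R)-6,7-dihydroxy-4a,5-dimethyl-5,6,7,8-tetrahydronaphthalen-2(4aH)-one | O[C@H]1[C@H](O)CC2=CC(=O)C=C[C@]2(C)[C@H]1C
F7 | step 15 | (4aR,5R,6R,7R)-6-hydroxy-4a,5-dimethyl-7-[(triethylsilyl)oxy]-5,6,7,8-tetrahydronaphthalen-2(4aH)-one | O[C@H]1[C@H](O[Si](CC)(CC)CC)CC2=CC(=O)C=C[C@]2(C)[C@H]1C
F8 | step 15 | (1R,2R,3R,8aR)-1,8a-dimethyl-6-oxo-3-[(triethylsilyl)oxy]-1,2,3,4,6,8a-hexahydronaphthalen-2-yl (2E,4E,6S)-6-methylocta-2,4-dienoate | CC[C@H](C)/C=C/C=C/C(=O)O[C@H]1[C@H](O[Si](CC)(CC)CC)CC2=CC(=O)C=C[C@]2(C)[C@H]1C
F9 | step 17 | (3R,4R,4aR,5S)-3,4-epoxy-4a,5-dimethyl-3,4,5,8-tetrahydronaphthalen-2(4aH)-one | C1=CCC2=CC(=O)[C@@H]3O[C@@H]3[C@]2(C)[C@H]1C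
F10 | step 17 | (4aS,5S)-3-hydroxy-4a,5-dimethyl-5,8-dihydronaphthalen-2(4aH)-one | C1=CCC2=CC(=O)C(O)=C[C@]2(C)[C@H]1C
F11 | step 17 | (8S,8aS)-8,8a-dimethyl-3-oxo-3,5,8,8a-tetrahydronaphthalen-2-yl acetate | C1=CCC2=CC(=O)C(OC(C)=O)=C[C@]2(C)[C@H]1C
F12 | step 17 | 6,7-epoxy-8,8a-dimethyl-3-oxo-3,5,6,7,8,8a-hexahydronaphthalen-2-yl acetate (2α,3α-oxirane in target numbering) | C[C@H]1[C@@H]2O[C@@H]2CC3=CC(=O)C(OC(C)=O)=C[C@]13C
F13 | step 17 | (1R,2R,3R,8aS)-7-acetoxy-3-hydroxy-1,8a-dimethyl-6-oxo-1,2,3,4,6,8a-hexahydronaphthalen-2-yl (2E,4E,6S)-6-methylocta-2,4-dienoate | CC[C@H](C)/C=C/C=C/C(=O)O[C@H]1[C@H](O)CC2=CC(=O)C(OC(C)=O)=C[C@]2(C)[C@H]1C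
A1 | alternative 1 | 3β-hydroxy-4β-methyl-Δ5(10)-octalin-8-one ethylene ketal (target numbering) | O[C@H]1CCC2=C(CCC3(C2)OCCO3)[C@H]1C
A2 | alternative 1 | 3β-hydroxy-4β-methyl-5β,10β-methanodecalin-8-one ethylene ketal (target numbering; hydroxyl, methyl and bridge on one face) | O[C@H]1CC[C@]23CC4(OCCO4)CC[C@]2(C3)[C@H]1C
A3 | alternative 2 | 6-[(tert-butyldimethylsilyl)oxy]-7-[(4-methoxybenzyl)oxy]-8,9-dimethyldec-9-ene-2,4-dione (C6, C7, C8 configured as C2, C3, C4 of the target) | CC(=O)CC(=O)C[C@@H](O[Si](C)(C)C(C)(C)C)[C@H](OCc1ccc(OC)cc1)[C@H](C)C(C)=C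
A4 | alternative 2 | ring A cyclohexanone with the C5 methyl and the 3-oxobutyl chain (1,5-diketone), O2 silylated, O3 4-methoxybenzylated | COc1ccc(cc1)CO[C@H]1[C@H](O[Si](C)(C)C(C)(C)C)CC(=O)[C@](C)(CCC(C)=O)[C@H]1C
A5 | alternative 3 | 4-methyl-4-(3-oxobutyl)cyclohexa-2,5-dien-1-one | CC(=O)CCC1(C)C=CC(=O)C=C1
A6 | alternative 3 | cis-4a-methyl-4a,5,6,8a-tetrahydronaphthalene-2,7(1H,8H)-dione | O=C1C[C@@H]2CC(=O)CC[C@]2(C)C=C1
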